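The synthesis rests on cutting the benzene ring itself. Its two adjacent carbons that bear the lactone C=O and the macrocyclic CH2 (C-14a and C-10a) are taken as the C≡C of a 12-membered ynolide, and the other four arene carbons (C–OMe, CH, C–OH, CH) as a 1,3-dioxygenated butadiene. One Diels–Alder/aromatisation thus annulates the arene onto the preformed macrolactone and delivers OMe ortho and free OH para to the carbonyl, i.e. (R)-lasiodiplodin. The precursor is (R)-12-methyloxacyclododec-3-yn-2-one, made from (R)-propylene oxide and oct-1-yne. An ortho-aminomethylation and an o-quinone methide hetero-Diels–Alder reaction with (S)-3,5-dimethyl-2,3-dihydrofuran then build the cis-fused furo-pyran ketal.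

Key step: step 7

Remark: arene positions use the 2-benzoxacyclododecin numbering of lasiodiplodin (C-10a carries the macrocyclic CH2, C-11 H, C-12 OH, C-13 H, C-14 OMe, C-14a the C=O); intermediates are numbered when they exist as a discrete species before the next event, whereas the equilibrating allene/alkyne salts of step 2 and fleeting tetrahedral adducts are not.

Step 1
Reactants: 1 oct-1-yne; 2 (R)-2-methyloxirane [(R)-propylene oxide]
Product: 4 (R)-undec-4-yn-2-ol, via lithium octynide 3 (not isolated)
Conditions: n-BuLi, THF, −78 → 0 °C; then 2, DMPU, 0 °C → rt; H2O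
Reagents that add atoms: none
Why: SN2 opening of a terminal epoxide by a lithium acetylide takes place at the unsubstituted CH2, so the stereocentre is not touched and (R) is carried over from 2.

Step 2
Reactants: 4 (R)-undec-4-yn-2-ol
Product: 5 (R)-undec-10-yn-2-ol
Conditions: KH, H2N(CH2)3NH2, 0 °C → rt; then H2O
Reagents that add atoms: none
Why: In the alkyne zipper reaction (potassium 3-aminopropylamide) successive propargyl/allenyl proton shifts walk the triple bond down the chain until it is trapped as the terminal acetylide, while the carbinol centre, held as its alkoxide, should keep its (R) configuration.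

Step 3
Reactants: 5 (R)-undec-10-yn-2-ol
Product: 7 (R)-11-hydroxydodec-2-ynoic acid, via dilithiated alkynol 6 (not isolated)
Conditions: n-BuLi (2.2 equiv), THF, −78 → −20 °C; CO2 (g), −78 °C → rt; 1 M HCl
Reagents that add atoms: carbon dioxide, O=C=O
Why: Carboxylation of a terminal acetylide: the alkoxide–acetylide dianion takes up CO2 at the sp carbon, and any alkyl carbonate formed at oxygen reverts on acidification, so the alcohol needs no protection.

Step 4
Reactants: 7 (R)-11-hydroxydodec-2-ynoic acid
Product: 9 (R)-12-methyloxacyclododec-3-yn-2-one, via mixed anhydride 8 (not isolated)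
Conditions: 2,4,6-Cl3C6H2COCl, Et3N, THF, rt; then syringe pump into DMAP, toluene, 60–80 °C (ca. 2 mM)
Reagents that add atoms: none
Why: Yamaguchi macrolactonisation: the acid is activated as the mixed anhydride and, at high dilution, the secondary alcohol attacks the acyl carbon to close the 12-membered ring, which accommodates the linear C–C≡C–C unit; no bond to the stereocentre is broken, so (R) is retained.

Step 5
Reactants: 10 1,1-dimethoxyethene
Product: 11 4,4-dimethoxybut-3-en-2-one
Conditions: AcCl, Et3N, Et2O, 0 °C → rt
Reagents that add atoms: acetyl chloride, CC(=O)Cl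
Why: C-Acylation of a ketene acetal: the nucleophilic CH2 of 10 attacks the acid chloride and the amine removes HCl from the oxocarbenium intermediate to give the push–pull enone.

Step 6
Reactants: 11 4,4-dimethoxybut-3-en-2-one
Product: 13 1,1-dimethoxy-3-(trimethylsilyloxy)buta-1,3-diene, via lithium dienolate 12 (not isolated)
Conditions: LDA, THF, −78 °C; TMSCl, −78 °C → rt; pentane, filter, distil
Reagents that add atoms: chlorotrimethylsilane, C[Si](C)(C)Cl
Why: Kinetic enolisation of the methyl ketone (its only enolisable position) followed by O-silylation (silyl enol ether formation) gives the 2-silyloxydiene, and the non-aqueous work-up protects the ketene acetal.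

Step 7
Reactants: 9 (R)-12-methyloxacyclododec-3-yn-2-one; 13 1,1-dimethoxy-3-(trimethylsilyloxy)buta-1,3-diene
Product: 16 (R)-lasiodiplodin, via cyclohexadiene cycloadduct 14 (not isolated), via lasiodiplodin trimethylsilyl ether 15 (not isolated)
Conditions: 13 (4 equiv, in portions), toluene (ca. 2 M in 9), sealed tube, 130–140 °C; then 1 M HCl, THF, rt
Reagents that add atoms: none
Why: The electron-rich diene 13 adds to the electron-poor C≡C of 9 in a thermal, concerted but strongly asynchronous [4+2] cycloaddition, its CH2 terminus bonding to the ynoate β-carbon and its C(OMe)2 terminus to the α-carbon, to give cyclohexa-1,4-diene 14; 1,4-elimination of methanol (OMe from the ketal carbon, H from the ring CH2) aromatises 14 to silyl ether 15 and dilute acid frees the phenol. The closest known reaction type is the Diels–Alder/aromatisation of 1,1-dialkoxy-3-silyloxybuta-1,3-dienes with acetylenic esters to 2-alkoxy-4-hydroxybenzoates. The benzene ring is closed by intermolecular cycloaddition (two C–C bonds, C-14 to C-14a and C-11 to C-10a, made in one annulation) onto the two sp carbons of the intact 12-membered lactone, so no macrocyclisation is asked of this step. No stereocentre is created and the (R) centre at C-3 lies far from the reacting atoms. The selectivity needed is regiochemical, OMe ortho and OH para to the carbonyl, and it is secured by matched polarisation: the largest HOMO coefficient of 13 sits on the CH2 terminus towards which both oxygen donors push, the largest LUMO coefficient of 9 on the β-carbon of the ynoate. The β-alkyl ynoate held in a ring is a sluggish dienophile, hence the excess of diene, the high concentration and 130–140 °C.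

Step 8
Reactants: 16 (R)-lasiodiplodin
Product: 17 (R)-11-(morpholin-4-ylmethyl)lasiodiplodin
Conditions: morpholine, 37% aq. CH2O, MeOH, reflux
Reagents that add atoms: formaldehyde, C=O; morpholine, C1COCCN1
Why: Phenolic Mannich reaction: the N-methylenemorpholinium ion formed in situ substitutes ortho to the OH, and of the two ortho CH positions C-11 (para to OMe, next to the alkyl chain, the site orcinol-type phenols prefer) should react rather than C-13, which is squeezed between two oxygen-bearing carbons; the hindered 2,6-disubstituted benzoate lactone should resist aminolysis.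

Step 9
Reactants: 18 (R)-4-benzyl-3-propanoyloxazolidin-2-one
Product: 20 (R)-4-benzyl-3-[(S)-2-methylpent-4-ynoyl]oxazolidin-2-one, via sodium Z-enolate 19 (not isolated)
Conditions: NaHMDS, THF, −78 °C; HC≡CCH2Br, −78 → −40 °C
Reagents that add atoms: propargyl bromide (3-bromoprop-1-yne), C#CCBr
Why: Evans asymmetric alkylation: the chelated sodium (Z)-enolate is alkylated on the face opposite the benzyl group of the (R)-auxiliary, which sets the new α-stereocentre as (S), and any minor diastereomer is removable by chromatography.

Step 10
Reactants: 20 (R)-4-benzyl-3-[(S)-2-methylpent-4-ynoyl]oxazolidin-2-one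
Product: 21 (S)-2-methylpent-4-yn-1-ol
Conditions: LiBH4, H2O (1 equiv), Et2O, 0 °C; careful concentration, distil
Reagents that add atoms: none
Why: Reductive cleavage of the N-acyloxazolidinone by borohydride at the exocyclic carbonyl gives the primary alcohol without touching the α-stereocentre or the alkyne and returns the auxiliary.

Step 11
Reactants: 21 (S)-2-methylpent-4-yn-1-ol
Product: 23 (S)-3,5-dimethyl-2,3-dihydrofuran, via exocyclic enol ether 22 (not isolated)
Conditions: NaNH2 (5 mol %), neat, 110 °C; distil, store cold over K2CO3
Reagents that add atoms: none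
Why: Base-catalysed cycloisomerisation of a 4-pentyn-1-ol: the alkoxide adds 5-exo-dig to the alkyne and the first-formed exocyclic enol ether shifts on continued heating to the more substituted endocyclic isomer; the stereocentre takes no part and stays (S).

Step 12
Reactants: 17 (R)-11-(morpholin-4-ylmethyl)lasiodiplodin; 23 (S)-3,5-dimethyl-2,3-dihydrofuran
Product: 26 lasiodiplactone A, via N-methylmorpholinium iodide 24 (not isolated), via o-quinone methide 25 (not isolated)
Conditions: MeI (1.2 equiv), 23 (4 equiv), toluene, rt then 80 °C (sealed tube); NaHCO3 work-up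
Reagents that add atoms: none
Why: N-Methylation makes the amine a leaving group and warming expels 4-methylmorpholine from the phenol to give o-quinone methide 25, which the enol ether traps in an inverse-electron-demand hetero-Diels–Alder reaction (exocyclic CH2 to C-4 of 23, carbonyl O to C-5), so that suprafacial addition fixes the cis ring fusion while approach anti to the C-3 methyl group next to the bond-forming carbon should set the ring-fusion CH (S) and the ketal carbon (S) relative to the existing (S) centre; the macrolide centre is too remote to interfere.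

Compound list
1 | oct-1-yne | C#CCCCCCC | starting material
2 | (R)-2-methyloxirane [(R)-propylene oxide] | C[C@@H]1CO1 | starting material
3 | lithium oct-1-yn-1-ide | [Li+].[C-]#CCCCCCC | intermediate
4 | (R)-undec-4-yn-2-ol | C[C@@H](O)CC#CCCCCCC | intermediate
5 | (R)-undec-10-yn-2-ol | C[C@@H](O)CCCCCCCC#C | intermediate
6 | dilithium salt of 5 (alkoxide and terminal acetylide) | C[C@@H]([O-])CCCCCCCC#[C-].[Li+].[Li+] | intermediate
7 | (R)-11-hydroxydodec-2-ynoic acid | C[C@@H](O)CCCCCCCC#CC(=O)O | intermediate
8 | mixed anhydride of 7 with 2,4,6-trichlorobenzoic acid | C[C@@H](O)CCCCCCCC#CC(=O)OC(=O)c1c(Cl)cc(Cl)cc1Cl | intermediate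
9 | (R)-12-methyloxacyclododec-3-yn-2-one (12-membered ynolide) | O=C1O[C@H](C)CCCCCCCC#C1 | intermediate
10 | 1,1-dimethoxyethene | C=C(OC)OC | starting material
11 | 4,4-dimethoxybut-3-en-2-one | CC(=O)C=C(OC)OC | intermediate
12 | lithium 4,4-dimethoxybuta-1,3-dien-2-olate | [Li+].[O-]C(=C)C=C(OC)OC | intermediate
13 | 1,1-dimethoxy-3-(trimethylsilyloxy)buta-1,3-diene | COC(OC)=CC(=C)O[Si](C)(C)C | intermediate
14 | primary [4+2] adduct: cyclohexa-1,4-diene fused to the lactone across the former alkyne, C(OMe)2 next to the carbon bearing C=O, ring CH2 next to the carbon bearing the macrocyclic CH2, OSiMe3 on the second ring alkene, (R) at the carbinol carbon | COC1(OC)C=C(O[Si](C)(C)C)CC2=C1C(=O)O[C@H](C)CCCCCCC2 | intermediate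
15 | (R)-lasiodiplodin 12-O-trimethylsilyl ether | COc1cc(O[Si](C)(C)C)cc2c1C(=O)O[C@H](C)CCCCCCC2 | intermediate
16 | (R)-lasiodiplodin [(3R)-12-hydroxy-14-methoxy-3-methyl-3,4,5,6,7,8,9,10-octahydro-1H-2-benzoxacyclododecin-1-one] | COc1cc(O)cc2c1C(=O)O[C@H](C)CCCCCCC2 | intermediate
17 | (R)-11-(morpholin-4-ylmethyl)lasiodiplodin | COc1cc(O)c(CN2CCOCC2)c2c1C(=O)O[C@H](C)CCCCCCC2 | intermediate
18 | (R)-4-benzyl-3-propanoyloxazolidin-2-one | CCC(=O)N1[C@H](Cc2ccccc2)COC1=O | starting material
19 | sodium (Z)-enolate of 18 | C/C=C(\[O-])N1[C@H](Cc2ccccc2)COC1=O.[Na+] | intermediate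
20 | (R)-4-benzyl-3-[(S)-2-methylpent-4-ynoyl]oxazolidin-2-one | C#CC[C@H](C)C(=O)N1[C@H](Cc2ccccc2)COC1=O | intermediate
21 | (S)-2-methylpent-4-yn-1-ol | C#CC[C@H](C)CO | intermediate
22 | (S)-4-methyl-2-methylideneoxolane | C=C1C[C@H](C)CO1 | intermediate
23 | (S)-3,5-dimethyl-2,3-dihydrofuran | CC1=C[C@H](C)CO1 | intermediate
24 | 4-methylmorpholinium iodide of 17 (N-methylated at the morpholine nitrogen) | COc1cc(O)c(C[N+]2(C)CCOCC2)c2c1C(=O)O[C@H](C)CCCCCCC2.[I-] | intermediate
25 | o-quinone methide of lasiodiplodin (C-12 carbonyl, exocyclic CH2 on C-11), (R) at C-3 | COC1=CC(=O)C(=C)C2=C1C(=O)O[C@H](C)CCCCCCC2 | intermediate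
26 | lasiodiplactone A: (R)-lasiodiplodin bridged from O-12 and C-11 by a cis-fused tetrahydrofuro-pyran ketal, ketal carbon (S, bearing CH3), ring-fusion CH (S), CH(CH3) (S), macrolide C-3 (R) | COc1cc2c(c3c1C(=O)O[C@H](C)CCCCCCC3)C[C@H]1[C@H](C)CO[C@@]1(C)O2 | target

Total step count: 12. Longest linear sequence: 7 steps (steps 1, 2, 3, 4, 7, 8, 12).

Steps most likely to fail

Step 7. The hindered β-alkyl ynoate may react more slowly than the acyclic ketene-acetal diene desilylates or polymerises at the temperature required, so that little cycloadduct forms. The fallback sets out from 9 and comes back at 15. Kinetic α′-deprotonation of commercial 3-methoxycyclohex-2-en-1-one (LDA, THF, −78 °C) and silylation (TMSCl) would give 1-methoxy-3-(trimethylsilyloxy)cyclohexa-1,3-diene F1, an s-cis-locked and thermally sturdier diene of the same polarity. Heated with 9 (neat or in mesitylene, 150–180 °C) it should give the bicyclo[2.2.2]octadiene adduct F2 (bridgehead OMe next to the carbon bearing C=O, any bridgehead configuration). At that temperature F2 expels its ethano bridge as ethylene by retro-Diels–Alder reaction (Alder–Rickert sequence) and lands on silyl ether 15, which the acid work-up of step 7 converts into 16.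

Step 12. Oligomerisation of the o-quinone methide may outrun its capture by the volatile, acid-sensitive enol ether, and facial discrimination by a single methyl group may be weak. The fallback sets out from 17 and comes back at 26, forming the C–C bond and the ketal in separate, substrate-controlled events. Compound 17 is quaternised with MeI to 24 (volatiles removed) and added to 2.2 equiv of the lithium enolate of commercial (S)-4-methyldihydrofuran-2(3H)-one (O=C1C[C@H](C)CO1; LDA, THF, −78 → 0 °C). One equivalent deprotonates the phenol and releases 25; the second adds to its CH2 (Michael addition of a lactone enolate to an o-quinone methide) trans to the neighbouring methyl group, the usual outcome for β-substituted γ-butyrolactone enolates, giving the trans-(3S,4S)-3-(arylmethyl)-4-methyl-γ-butyrolactone F3. MeLi (2.2 equiv, THF, −78 °C; the phenoxide and the hindered macrolactone should be spared) would turn the γ-lactone into the methyl lactol F4. Catalytic PPTS (CH2Cl2, 4 Å MS, rt) then closes the mixed ketal with the phenol, cis fusion being the only unstrained mode, to give 26.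

Step 8. Aminomethylation may occur at C-13 or twice, or the ester-deactivated phenol may react sluggishly. The fallback sets out from 16 and comes back at 25, introducing the carbon at the aldehyde oxidation level through a chelated magnesium phenoxide, a process with a strong preference for the ortho position para to a meta-alkoxy group. Magnesium-mediated ortho-formylation (MgCl2, Et3N, paraformaldehyde, MeCN, reflux) would give (R)-11-formyllasiodiplodin F5. NaBH4 (MeOH, 0 °C) reduces it to the salicyl alcohol (R)-11-(hydroxymethyl)lasiodiplodin F6. Heating F6 with 23 (toluene, 150–170 °C, sealed tube) dehydrates it to 25, which is trapped as in step 12.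

Further compounds
F1 | step 7 | 1-methoxy-3-(trimethylsilyloxy)cyclohexa-1,3-diene | COC1=CC(O[Si](C)(C)C)=CCC1
F2 | step 7 | bicyclo[2.2.2]octa-2,5-diene adduct of F1 and 9 (bridgehead OMe next to the carbon bearing C=O, OSiMe3 on the second alkene, ethano bridge), (R) at the carbinol carbon | COC12CCC(C(O[Si](C)(C)C)=C1)C1=C2C(=O)O[C@H](C)CCCCCCC1
F3 | step 12 | (R)-lasiodiplodin carrying at C-11 a [(3S,4S)-4-methyl-2-oxooxolan-3-yl]methyl group (trans lactone) | COc1cc(O)c(C[C@H]2[C@H](C)COC2=O)c2c1C(=O)O[C@H](C)CCCCCCC2
F4 | step 12 | methyl lactol of F3 (2-hydroxy-2,4-dimethyloxolan-3-yl)methyl at C-11, anomeric mixture | COc1cc(O)c(C[C@H]2[C@H](C)COC2(C)O)c2c1C(=O)O[C@H](C)CCCCCCC2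
F5 | step 8 | (R)-11-formyllasiodiplodin | COc1cc(O)c(C=O)c2c1C(=O)O[C@H](C)CCCCCCC2
F6 | step 8 | (R)-11-(hydroxymethyl)lasiodiplodin | COc1cc(O)c(CO)c2c1C(=O)O[C@H](C)CCCCCCC2
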